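**Strategy.** Ring C of the target (O1–C2–C3–C4–C4a–C8a) is cut into a four-atom heterodiene (O1, C8a, C4a, C4), an ortho-quinone methide grown from protected phloroglucinaldehyde, and a two-carbon unit (C2, C3), the vinyl group of a 3-geranyl-4-oxygenated styrene. One inverse-demand hetero-Diels–Alder reaction under a chiral Brønsted acid should form O1–C2 and C3–C4, close the pyran ring and set C2. C4 arrives as a methyl ether and is raised to the ketone afterwards. The precursors are 2-hydroxy-4,6-bis(methoxymethoxy)benzaldehyde and MOM-protected 2-geranyl-4-vinylphenol; MOM ethers keep every oxygen a strong donor and come off last.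

Key step: step 5

Assumption (chemistry): the sense of induction of the chiral acid in step 5 cannot be predicted with confidence, so the catalyst antipode that gives the (2S) adduct is taken to be found in a first screen (both antipodes are accessible); 4-bromo-2-iodophenol is taken as a commercial starting material.

**Step 1**
Reactants: 1 2,4,6-trihydroxybenzaldehyde
Product: 2 2-hydroxy-4,6-bis(methoxymethoxy)benzaldehyde
Conditions: MOMCl (2.2 equiv), i-Pr2NEt (2.5 equiv), CH2Cl2, 0 °C → rt
Reagents that add atoms: chloromethyl methyl ether, COCCl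
Why: O-alkylation (MOM protection) should stop at the bis-ether because the last ortho hydroxyl is locked in a hydrogen bond to the aldehyde carbonyl and is the least nucleophilic.

**Step 2**
Reactants: 3 4-bromo-2-iodophenol
Product: 4 4-bromo-2-iodo-1-(methoxymethoxy)benzene
Conditions: MOMCl (1.2 equiv), i-Pr2NEt (1.5 equiv), CH2Cl2, 0 °C → rt
Reagents that add atoms: chloromethyl methyl ether, COCCl
Why: Standard MOM protection of a phenol by O-alkylation; the ether later assists the ortho iodine–magnesium exchange by chelation and keeps the oxygen a para donor for the styrene.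

**Step 3**
Reactants: 4 4-bromo-2-iodo-1-(methoxymethoxy)benzene; 5 geranyl bromide
Product: 7 4-bromo-2-[(2E)-3,7-dimethylocta-2,6-dien-1-yl]-1-(methoxymethoxy)benzene, via arylmagnesium chloride 6 (not isolated)
Conditions: i-PrMgCl·LiCl (1.05 equiv), THF, −20 °C; then CuBr·SMe2 (10 mol %), 5 (1.1 equiv), −20 → 0 °C
Reagents that add atoms: none
Why: Iodine–magnesium exchange is much faster at the iodide ortho to the chelating OMOM group than at the bromide, and copper-catalysed allylic substitution of the aryl Grignard on the primary allylic bromide should give the linear product with the E alkene retained, since attack at the far end would have to build a quaternary carbon.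

**Step 4**
Reactants: 7 4-bromo-2-[(2E)-3,7-dimethylocta-2,6-dien-1-yl]-1-(methoxymethoxy)benzene
Product: 8 2-[(2E)-3,7-dimethylocta-2,6-dien-1-yl]-1-(methoxymethoxy)-4-vinylbenzene
Conditions: vinylboronic acid pinacol ester (1.3 equiv), Pd(dppf)Cl2 (3 mol %), K2CO3, dioxane/H2O, 80 °C; product stored cold over BHT
Reagents that add atoms: vinylboronic acid pinacol ester, C=CB1OC(C)(C)C(C)(C)O1
Why: Suzuki–Miyaura coupling of an aryl bromide with a vinylboronate; the isolated trisubstituted alkenes and the MOM ether are inert to Pd(0) and carbonate.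

**Step 5**
Reactants: 2 2-hydroxy-4,6-bis(methoxymethoxy)benzaldehyde; 8 2-[(2E)-3,7-dimethylocta-2,6-dien-1-yl]-1-(methoxymethoxy)-4-vinylbenzene
Product: 11 (2S,4S)-cis-2-{3-[(2E)-3,7-dimethylocta-2,6-dien-1-yl]-4-(methoxymethoxy)phenyl}-4-methoxy-5,7-bis(methoxymethoxy)chromane, via dimethyl acetal 9 (not isolated), via ortho-quinone methide 10 (not isolated)
Conditions: HC(OMe)3 (1.5 equiv), 3,3′-bis(2,4,6-triisopropylphenyl)-BINOL N-triflylphosphoramide (5 mol %, antipode per the assumption), 5 Å MS, toluene, rt 30 min, then −40 °C, slow addition of 8 (1.2 equiv); Et3N quench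
Reagents that add atoms: trimethyl orthoformate, COC(OC)OC
Why: Proposed new method: the acid and the orthoformate convert 2 into acetal 9 and ionise it to the 2-hydroxyaryl methoxycarbenium ion (O-protonated 10), held to the chiral phosphoramide anion by ion pairing and by its phenolic O–H; the CH2 terminus of styrene 8 bonds to the carbenium carbon (C3–C4) and the phenolic oxygen captures the developing 4-alkoxybenzylic cation (O1–C2) in an asynchronous inverse-demand [4+2] hetero-Diels–Alder reaction. The closest known reaction types are the achiral acid-promoted cycloaddition of salicylaldehyde/orthoformate-derived methoxy ortho-quinone methides with styrenes to cis-4-methoxyflavans and chiral phosphoric-acid-type catalysis of ortho-quinone methide cycloadditions with styrenes. The pyran ring closes by the cycloaddition itself, which in the stepwise limit is a 6-exo-trig capture of the benzylic cation by oxygen. C2 is set by the face of the heterodiene left open in the catalyst pocket, the (2S) sense being secured by the choice of catalyst antipode; C4 should follow as cis from an endo placement of the aryl group and is removed in steps 6 and 7. The step needs regioselectivity, which polarity dictates (nucleophilic CH2 to electrophilic C4, cation-stabilised benzylic carbon to oxygen), and chemoselectivity for the vinyl group over the geranyl alkenes, which the much higher nucleophilicity of a 4-alkoxystyrene should provide. The cold, anhydrous and only weakly acidic medium should leave the MOM ethers and the trisubstituted alkenes intact.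

**Step 6**
Reactants: 11 (2S,4S)-cis-4-methoxyflavan tris-MOM ether
Product: 12 (2S)-2-{3-[(2E)-3,7-dimethylocta-2,6-dien-1-yl]-4-(methoxymethoxy)phenyl}-5,7-bis(methoxymethoxy)chroman-4-ol (mixture of C4 epimers)
Conditions: PPTS (10 mol %), THF/H2O 3:1, 0.02 M, 0 °C → rt; NaHCO3 quench, crude alcohol used directly
Reagents that add atoms: water, O
Why: SN1 hydrolysis, because the C4 methyl ether sits on a benzylic carbon backed by three donor oxygens (O1, 5-O, 7-O) and should ionise under acid far too weak to touch the MOM ethers or the alkenes; excess water captures the cation, C2 is not involved and the C4 configuration does not matter.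

**Step 7**
Reactants: 12 (2S)-flavan-4-ol tris-MOM ether
Product: 13 (2S)-2-{3-[(2E)-3,7-dimethylocta-2,6-dien-1-yl]-4-(methoxymethoxy)phenyl}-5,7-bis(methoxymethoxy)chroman-4-one
Conditions: Dess–Martin periodinane (1.3 equiv), NaHCO3 (3 equiv), CH2Cl2, 0 °C → rt
Reagents that add atoms: none
Why: Dess–Martin oxidation of a secondary benzylic alcohol under bicarbonate buffer should merge both C4 epimers into one ketone without affecting MOM ethers, alkenes or the C2 stereocentre, which is not alpha to the new carbonyl.

**Step 8**
Reactants: 13 (2S)-flavanone tris-MOM ether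
Product: 14 (2S)-5,7-dihydroxy-2-{4-hydroxy-3-[(2E)-3,7-dimethylocta-2,6-dien-1-yl]phenyl}chroman-4-one [(2S)-3′-geranylnaringenin]
Conditions: 3 M aq HCl/MeOH (1:10), 40 °C, stopped at full conversion; NaHCO3 work-up
Reagents that add atoms: none
Why: Acid-catalysed acetal exchange (methanolysis) should remove the three aryl MOM ethers, the 5-O-MOM group being assisted by the peri carbonyl, and dilute acid at moderate temperature is chosen as a window in which the geranyl chain and the C2 centre of a flavanone are expected to survive.

**Compound list**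
1 | 2,4,6-trihydroxybenzaldehyde | O=Cc1c(O)cc(O)cc1O | starting material
2 | 2-hydroxy-4,6-bis(methoxymethoxy)benzaldehyde | O=Cc1c(O)cc(OCOC)cc1OCOC | intermediate
3 | 4-bromo-2-iodophenol | Oc1ccc(Br)cc1I | starting material
4 | 4-bromo-2-iodo-1-(methoxymethoxy)benzene | COCOc1ccc(Br)cc1I | intermediate
5 | geranyl bromide, (2E)-1-bromo-3,7-dimethylocta-2,6-diene | CC(C)=CCC/C(C)=C/CBr | starting material
6 | [5-bromo-2-(methoxymethoxy)phenyl]magnesium chloride, LiCl complex (not isolated) | COCOc1ccc(Br)cc1[Mg]Cl | intermediate
7 | 4-bromo-2-[(2E)-3,7-dimethylocta-2,6-dien-1-yl]-1-(methoxymethoxy)benzene | CC(C)=CCC/C(C)=C/Cc1cc(Br)ccc1OCOC | intermediate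
8 | 2-[(2E)-3,7-dimethylocta-2,6-dien-1-yl]-1-(methoxymethoxy)-4-vinylbenzene | CC(C)=CCC/C(C)=C/Cc1cc(C=C)ccc1OCOC | intermediate
9 | 2-(dimethoxymethyl)-3,5-bis(methoxymethoxy)phenol (not isolated) | COC(OC)c1c(O)cc(OCOC)cc1OCOC | intermediate
10 | 6-(methoxymethylidene)-3,5-bis(methoxymethoxy)cyclohexa-2,4-dien-1-one (not isolated; exocyclic geometry not fixed, it equilibrates through the protonated form) | COC=C1C(=O)C=C(OCOC)C=C1OCOC | intermediate
11 | (2S,4S)-cis-2-{3-[(2E)-3,7-dimethylocta-2,6-dien-1-yl]-4-(methoxymethoxy)phenyl}-4-methoxy-5,7-bis(methoxymethoxy)chromane | CC(C)=CCC/C(C)=C/Cc1cc([C@@H]2C[C@H](OC)c3c(OCOC)cc(OCOC)cc3O2)ccc1OCOC | intermediate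
12 | (2S)-2-{3-[(2E)-3,7-dimethylocta-2,6-dien-1-yl]-4-(methoxymethoxy)phenyl}-5,7-bis(methoxymethoxy)chroman-4-ol, C4 epimer mixture | CC(C)=CCC/C(C)=C/Cc1cc([C@@H]2CC(O)c3c(OCOC)cc(OCOC)cc3O2)ccc1OCOC | intermediate
13 | (2S)-2-{3-[(2E)-3,7-dimethylocta-2,6-dien-1-yl]-4-(methoxymethoxy)phenyl}-5,7-bis(methoxymethoxy)chroman-4-one | CC(C)=CCC/C(C)=C/Cc1cc([C@@H]2CC(=O)c3c(OCOC)cc(OCOC)cc3O2)ccc1OCOC | intermediate
14 | (2S)-5,7-dihydroxy-2-{4-hydroxy-3-[(2E)-3,7-dimethylocta-2,6-dien-1-yl]phenyl}chroman-4-one | CC(C)=CCC/C(C)=C/Cc1cc([C@@H]2CC(=O)c3c(O)cc(O)cc3O2)ccc1O | target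

**Total step count:** 8
**Longest linear sequence:** 7 steps (steps 2–8, from 3 to 14)

**Steps most likely to fail**

Step 5. The ion pair may discriminate poorly between the two faces of the heterodiene, or the acid may start cationic oligomerisation of the alkoxystyrene before the cycloaddition turns over. The fallback uses known chemistry, sets out from 2 and 8 and returns at 13. An achiral acid (diphenyl phosphate or Sc(OTf)3 with trimethyl orthoformate, CH2Cl2, −20 °C) should give racemic cis-4-methoxyflavan tris-MOM ether F1. The conditions of steps 6 and 7 should then give racemic flavan-4-ol tris-MOM ether F2 and racemic flavanone tris-MOM ether F3. A Noyori-type asymmetric transfer hydrogenation (Rh(III)– or Ru(II)–TsDPEN catalyst, HCO2H/Et3N, EtOAc, rt) is run as a kinetic resolution to just past half conversion, with the ligand antipode that reduces the (2R)-ketone faster. It should leave (2S)-ketone 13 and turn the other enantiomer into (2R,4R)-cis-flavan-4-ol tris-MOM ether F4, which is removed by chromatography.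

Step 6. The C4 cation may lose a C3 proton to give the flav-3-ene, or alkylate an electron-rich ring of a second molecule, instead of being captured by water. The fallback sets out from 11 and returns at 13 in one operation; no new compound is made (F0). DDQ (1.2 equiv) in CH2Cl2/pH 7 buffer at 0 °C should abstract hydride from C4, the benzylic ether C–H activated by three ring oxygens. Water then adds to the methoxycarbenium ion and the hemiketal collapses to the ketone, so the flavan-4-ol is bypassed.

Step 8. Protic acid may cyclise the geranyl chain onto the freshly freed 4′-hydroxyl, add across the trisubstituted alkenes, or partly racemise C2 through ring opening. The fallback sets out from 13 and returns at 14 without a Brønsted acid. TMSOTf/2,2′-bipyridyl in CH2Cl2 at 0 °C should exchange the three aryl MOM ethers for silyl ethers, giving (2S)-3′-geranylnaringenin tris(trimethylsilyl) ether F5. Stirring with water at neutral pH and room temperature should then hydrolyse it to 14.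

**Further compounds**
F1 | step 5 | racemic cis-2-{3-[(2E)-3,7-dimethylocta-2,6-dien-1-yl]-4-(methoxymethoxy)phenyl}-4-methoxy-5,7-bis(methoxymethoxy)chromane | CC(C)=CCC/C(C)=C/Cc1cc(C2CC(OC)c3c(OCOC)cc(OCOC)cc3O2)ccc1OCOC
F2 | step 5 | racemic 2-{3-[(2E)-3,7-dimethylocta-2,6-dien-1-yl]-4-(methoxymethoxy)phenyl}-5,7-bis(methoxymethoxy)chroman-4-ol | CC(C)=CCC/C(C)=C/Cc1cc(C2CC(O)c3c(OCOC)cc(OCOC)cc3O2)ccc1OCOC
F3 | step 5 | racemic 2-{3-[(2E)-3,7-dimethylocta-2,6-dien-1-yl]-4-(methoxymethoxy)phenyl}-5,7-bis(methoxymethoxy)chroman-4-one | CC(C)=CCC/C(C)=C/Cc1cc(C2CC(=O)c3c(OCOC)cc(OCOC)cc3O2)ccc1OCOC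
F4 | step 5 | (2R,4R)-cis-2-{3-[(2E)-3,7-dimethylocta-2,6-dien-1-yl]-4-(methoxymethoxy)phenyl}-5,7-bis(methoxymethoxy)chroman-4-ol | CC(C)=CCC/C(C)=C/Cc1cc([C@H]2C[C@@H](O)c3c(OCOC)cc(OCOC)cc3O2)ccc1OCOC
F0 | step 6 | none | none
F5 | step 8 | (2S)-2-{3-[(2E)-3,7-dimethylocta-2,6-dien-1-yl]-4-(trimethylsilyloxy)phenyl}-5,7-bis(trimethylsilyloxy)chroman-4-one | CC(C)=CCC/C(C)=C/Cc1cc([C@@H]2CC(=O)c3c(O[Si](C)(C)C)cc(O[Si](C)(C)C)cc3O2)ccc1O[Si](C)(C)C
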